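**Retrosynthetic overview**

1. Feature: ring A is a phloroglucinol ring with carbon only at C6 (the stereogenic side chain), H at C8 and the ring C carbonyl carbon on C4a. Its oxygens on C5, C7 and C8a must be told apart, because only the one on C8a (para to C6) may become O1.
2. Target ⇐ BBr3 demethylation ⇐ ring C by Claisen–Schmidt condensation and I2/DMSO cyclisation of a 2-hydroxyacetophenone whose only free phenol is the oxygen para to C6. The acetyl group enters a ring A that is symmetric about the C6–C8a axis.
3. Ring A ⇐ benzannulation of 3-(benzyloxy)cyclobutenone with a chiral siloxyalkyne. Bonds C6–C7 and C4a–C5 form, and the oxygens arrive as OH, OSi(i-Pr)3 and OBn, the benzyl ether para to C6.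
4. Siloxyalkyne ⇐ (S)-3-phenylpent-4-ynoic acid (acetylide oxidation on the lithium carboxylate, then double silylation) ⇐ rhodium-catalysed asymmetric conjugate alkynylation of 5-benzylidene Meldrum's acid, which sets the only stereocentre.
5. Ring order: ring A (step 5), then ring C (step 10); ring B and the phenyl ring are bought.

Key step: step 5

Assumption: both antipodes of the bisphosphine of step 2 are available; the antipode that gives the 1R adduct 6 is fixed in a first run by correlating acid 8 with the S configuration.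

**Route**

Step 1
Reactants: 1 3-ethoxycyclobut-2-en-1-one; 2 benzyl alcohol
Product: 3 3-(benzyloxy)cyclobut-2-en-1-one
Conditions: 2 (3 equiv), PPTS (5 mol%), toluene, 40 °C, reduced pressure (EtOH stripped)
Reagents that add atoms: none
Why: Acid-catalysed transetherification of a vinylogous ester, in which benzyl alcohol adds to C3 of the protonated enone and ethanol is expelled and removed; benzyl is chosen because hydrogenolysis will later free this oxygen alone.

Step 2
Reactants: 4 5-benzylidene-2,2-dimethyl-1,3-dioxane-4,6-dione; 5 trimethylsilylacetylene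
Product: 6 2,2-dimethyl-5-[(1R)-1-phenyl-3-(trimethylsilyl)prop-2-yn-1-yl]-1,3-dioxane-4,6-dione
Conditions: Rh(acac)(C2H4)2 (5 mol%), 3,5-xylyl-MeO-BIPHEP (6 mol%, antipode giving 1R), 5 (2 equiv, slow addition), 1,2-dichloroethane, 15 °C
Reagents that add atoms: none
Why: Rhodium-catalysed enantioselective conjugate alkynylation, in which a chiral bisphosphine–rhodium acetylide adds to the doubly activated benzylidene acceptor on the face chosen by the ligand and so sets the only stereocentre (1R); the fast addition to this acceptor should outrun alkyne dimerisation.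

Step 3
Reactants: 6 2,2-dimethyl-5-[(1R)-1-phenyl-3-(trimethylsilyl)prop-2-yn-1-yl]-1,3-dioxane-4,6-dione
Product: 8 (3S)-3-phenylpent-4-ynoic acid, via silylated acid 7 (not isolated)
Conditions: DMF/H2O (10:1), 100 °C; then K2CO3 (3 equiv), MeOH, 0 °C → rt; 1 M HCl
Reagents that add atoms: water, O
Why: Hydrolytic decarboxylation of a 5-monosubstituted Meldrum's acid followed by methoxide-mediated protodesilylation of the alkynylsilane; the stereocentre is β to the carboxyl and not enolisable, and its descriptor changes from R to S only because ethynyl ranks below phenyl.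

Step 4
Reactants: 8 (3S)-3-phenylpent-4-ynoic acid
Product: 11 triisopropylsilyl (3R)-3-phenyl-5-[(triisopropylsilyl)oxy]pent-4-ynoate, via dilithium acetylide carboxylate 9 (not isolated), via dilithium ynolate carboxylate 10 (not isolated)
Conditions: LiN(SiMe3)2 (2.1 equiv), THF, −78 °C; t-BuOOLi (from t-BuOOH and LiN(SiMe3)2, 1.1 equiv), −78 → 0 °C; TIPSOTf (2.3 equiv), −78 → 0 °C; pentane, filtration through Et3N-deactivated silica
Reagents that add atoms: tert-butyl hydroperoxide (used as its lithium salt), CC(C)(C)OO; triisopropylsilyl trifluoromethanesulfonate, CC(C)[Si](C(C)C)(C(C)C)OS(=O)(=O)C(F)(F)F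
Why: Oxidation of a lithium acetylide to the lithium ynolate by lithium tert-butyl peroxide and O-silylation, a known siloxyalkyne synthesis; the carboxyl group is carried as its lithium carboxylate, which the amide base cannot enolise (an alkyl ester would compete with the alkyne for the base), and the silyl triflate then caps both oxygens.

Step 5
Reactants: 3 3-(benzyloxy)cyclobut-2-en-1-one; 11 triisopropylsilyl (3R)-3-phenyl-5-[(triisopropylsilyl)oxy]pent-4-ynoate
Product: 16 triisopropylsilyl (3R)-3-{4-(benzyloxy)-2-hydroxy-6-[(triisopropylsilyl)oxy]phenyl}-3-phenylpropanoate, via vinylketene 12 (not isolated), via vinylcyclobutenone 13 (not isolated), via dienylketene 14 (not isolated), via cyclohexadienone 15 (not isolated)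
Conditions: 3 (1.3 equiv), toluene (0.3 M), 80 → 110 °C, sealed tube, argon
Reagents that add atoms: none
Why: Danheiser benzannulation: thermal four-electron electrocyclic opening of 3 gives vinylketene 12, whose C=C adds [2+2] across the electron-rich triple bond of 11 to give 13; four-electron opening of 13 gives dienylketene 14, which closes and enolises through dienone 15 to the phenol. The closest known reactions are the thermal annulations of 3-alkyl- and 3-arylcyclobutenones with triisopropylsiloxyalkynes to monosilylated resorcinols; here the 3-alkoxy group and the stereogenic propargylic carbon are the untested features. Ring A is closed by a thermal disrotatory six-electron electrocyclisation of 14 (bond C7–C8, taking the hydroxyl-bearing carbon as C7), after the [2+2] step has made the two new skeletal bonds C6–C7 and C4a–C5. No lasting stereocentre is created (the sp3 ring carbon of 13 is lost on ring opening), and the propargylic centre is a spectator in a neutral, aprotic medium and keeps its R configuration. The selectivity needed is the regiochemistry of the [2+2] addition, and the polarisation of the siloxyalkyne secures it: the nucleophilic carbon β to oxygen, which carries the side chain, bonds to the ketene carbonyl carbon, so the side chain ends between OH and OSi(i-Pr)3 with the benzyloxy group para to it. Each oxygen thus carries a different label (H from the ketene carbonyl, silyl from the alkyne, benzyl from the cyclobutenone), which later allows the oxygen para to C6 to be freed alone as O1.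

Step 6
Reactants: 16 triisopropylsilyl (3R)-3-{4-(benzyloxy)-2-hydroxy-6-[(triisopropylsilyl)oxy]phenyl}-3-phenylpropanoate
Product: 18 methyl (3R)-3-[4-(benzyloxy)-2,6-dimethoxyphenyl]-3-phenylpropanoate, via diphenol carboxylate 17 (not isolated)
Conditions: Bu4NF (2.5 equiv), THF, 0 °C → rt; then K2CO3, MeI (excess), DMF/MeOH, rt
Reagents that add atoms: iodomethane, CI
Why: Fluoride cleaves the silyl ester and the aryl silyl ether, and Williamson methylation of the carboxylate and both phenoxides in the same pot (no acidic isolation, so the hydroxy acid cannot lactonise; the methanol co-solvent would reopen any lactonised material) makes ring A symmetric about the C6–C8a axis, with benzyl left on the oxygen para to C6.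

Step 7
Reactants: 18 methyl (3R)-3-[4-(benzyloxy)-2,6-dimethoxyphenyl]-3-phenylpropanoate
Product: 19 methyl (3R)-3-(4-hydroxy-2,6-dimethoxyphenyl)-3-phenylpropanoate
Conditions: H2 (1 atm), Pd/C (10%), EtOAc, rt
Reagents that add atoms: none
Why: Catalytic hydrogenolysis of the benzyl aryl ether frees only the oxygen para to C6 (the future O1); methyl ethers, the ester and the diarylmethine C–H are inert to hydrogen over Pd/C.

Step 8
Reactants: 19 methyl (3R)-3-(4-hydroxy-2,6-dimethoxyphenyl)-3-phenylpropanoate
Product: 21 methyl (3R)-3-(3-acetyl-4-hydroxy-2,6-dimethoxyphenyl)-3-phenylpropanoate, via difluoroboron chelate 20 (not isolated)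
Conditions: Ac2O (1.5 equiv), BF3·OEt2 (3 equiv), AcOH, 60 °C; then MeOH/H2O, 60 °C
Reagents that add atoms: acetic anhydride, CC(=O)OC(C)=O
Why: Boron trifluoride-mediated Friedel–Crafts (Fries-type) acetylation ortho to the free phenol, driven by the difluoroboron chelate; the two open ring positions are equivalent by symmetry, so a single acetophenone should result, and its hydroxyl/acetyl pair fixes O1, C8a, C4a and C4.

Step 9
Reactants: 21 methyl (3R)-3-(3-acetyl-4-hydroxy-2,6-dimethoxyphenyl)-3-phenylpropanoate; 22 4-methoxybenzaldehyde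
Product: 23 (3R)-3-{4-hydroxy-2,6-dimethoxy-3-[(2E)-3-(4-methoxyphenyl)prop-2-enoyl]phenyl}-3-phenylpropanoic acid
Conditions: 22 (1.3 equiv), KOH (50% aq, excess), MeOH, rt → 40 °C; then 1 M HCl, 0 °C
Reagents that add atoms: potassium hydroxide, [K+].[OH-]
Why: Claisen–Schmidt condensation of the methyl ketone enolate with the non-enolisable aldehyde and E1cB dehydration gives the (E)-chalcone, while the aqueous hydroxide saponifies the methyl ester, which is welcome because the acid is the target function; the stereocentre is β to the carboxylate and cannot epimerise.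

Step 10
Reactants: 23 (3R)-3-{4-hydroxy-2,6-dimethoxy-3-[(2E)-3-(4-methoxyphenyl)prop-2-enoyl]phenyl}-3-phenylpropanoic acid
Product: 24 (3R)-3-[5,7-dimethoxy-2-(4-methoxyphenyl)-4-oxo-4H-chromen-6-yl]-3-phenylpropanoic acid
Conditions: I2 (10 mol%), DMSO, 120 °C
Reagents that add atoms: none
Why: Iodine-catalysed oxidative cyclisation of a 2'-hydroxychalcone in DMSO, in which oxa-Michael closure by the only free phenol (6-endo at the enone β-carbon) and iodine-mediated dehydrogenation with DMSO as terminal oxidant form ring C, placing the side chain at C6 and not at C8.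

Step 11
Reactants: 24 (3R)-3-[5,7-dimethoxy-2-(4-methoxyphenyl)-4-oxo-4H-chromen-6-yl]-3-phenylpropanoic acid
Product: 25 (3R)-3-[5,7-dihydroxy-2-(4-hydroxyphenyl)-4-oxo-4H-chromen-6-yl]-3-phenylpropanoic acid
Conditions: BBr3 (8 equiv), CH2Cl2, −78 °C → rt; then THF/H2O, 0 °C; reversed-phase chromatography
Reagents that add atoms: none
Why: Lewis-acid demethylation of the three aryl methyl ethers by BBr3 (the chelated C5 ether first) and cold hydrolysis of the borates leave the carboxylic acid and the remote diarylmethine stereocentre untouched; the cold, brief aqueous quench is meant to avoid closure of the acid onto the C5 or C7 hydroxyl.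

**Compound list**

1 | 3-ethoxycyclobut-2-en-1-one | CCOC1=CC(=O)C1 | starting material
2 | benzyl alcohol | OCc1ccccc1 | starting material
3 | 3-(benzyloxy)cyclobut-2-en-1-one | O=C1C=C(OCc2ccccc2)C1 | intermediate
4 | 5-benzylidene-2,2-dimethyl-1,3-dioxane-4,6-dione (5-benzylidene Meldrum's acid) | CC1(C)OC(=O)C(=Cc2ccccc2)C(=O)O1 | starting material
5 | trimethylsilylacetylene | C#C[Si](C)(C)C | starting material
6 | 2,2-dimethyl-5-[(1R)-1-phenyl-3-(trimethylsilyl)prop-2-yn-1-yl]-1,3-dioxane-4,6-dione | CC1(C)OC(=O)C([C@H](c2ccccc2)C#C[Si](C)(C)C)C(=O)O1 | intermediate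
7 | (3R)-3-phenyl-5-(trimethylsilyl)pent-4-ynoic acid | O=C(O)C[C@H](c1ccccc1)C#C[Si](C)(C)C | intermediate (not isolated)
8 | (3S)-3-phenylpent-4-ynoic acid | O=C(O)C[C@H](c1ccccc1)C#C | intermediate
9 | dilithium (3S)-3-phenylpent-4-yn-5-id-1-oate (acetylide carboxylate) | [Li+].[Li+].[O-]C(=O)C[C@H](c1ccccc1)C#[C-] | intermediate (not isolated)
10 | dilithium (3R)-5-oxido-3-phenylpent-4-ynoate (ynolate carboxylate) | [Li+].[Li+].[O-]C(=O)C[C@H](c1ccccc1)C#C[O-] | intermediate (not isolated)
11 | triisopropylsilyl (3R)-3-phenyl-5-[(triisopropylsilyl)oxy]pent-4-ynoate | CC(C)[Si](C(C)C)(C(C)C)OC(=O)C[C@H](c1ccccc1)C#CO[Si](C(C)C)(C(C)C)C(C)C | intermediate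
12 | 3-(benzyloxy)buta-1,3-dien-1-one (vinylketene) | C=C(OCc1ccccc1)C=C=O | intermediate (not isolated)
13 | triisopropylsilyl (3R)-3-{3-[1-(benzyloxy)ethenyl]-4-oxo-2-[(triisopropylsilyl)oxy]cyclobut-1-en-1-yl}-3-phenylpropanoate (ring C3 epimers) | CC(C)[Si](C(C)C)(C(C)C)OC(=O)C[C@H](c1ccccc1)C1=C(O[Si](C(C)C)(C(C)C)C(C)C)C(C(=C)OCc2ccccc2)C1=O | intermediate (not isolated)
14 | triisopropylsilyl (3R)-7-(benzyloxy)-4-(oxomethylidene)-3-phenyl-5-[(triisopropylsilyl)oxy]octa-5,7-dienoate (dienylketene) | CC(C)[Si](C(C)C)(C(C)C)OC(=O)C[C@H](c1ccccc1)C(=C=O)C(O[Si](C(C)C)(C(C)C)C(C)C)=CC(=C)OCc1ccccc1 | intermediate (not isolated)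
15 | triisopropylsilyl (3R)-3-{4-(benzyloxy)-6-oxo-2-[(triisopropylsilyl)oxy]cyclohexa-1,3-dien-1-yl}-3-phenylpropanoate | CC(C)[Si](C(C)C)(C(C)C)OC(=O)C[C@H](c1ccccc1)C1=C(O[Si](C(C)C)(C(C)C)C(C)C)C=C(OCc2ccccc2)CC1=O | intermediate (not isolated)
16 | triisopropylsilyl (3R)-3-{4-(benzyloxy)-2-hydroxy-6-[(triisopropylsilyl)oxy]phenyl}-3-phenylpropanoate | CC(C)[Si](C(C)C)(C(C)C)OC(=O)C[C@H](c1ccccc1)c1c(O)cc(OCc2ccccc2)cc1O[Si](C(C)C)(C(C)C)C(C)C | intermediate
17 | (3R)-3-[4-(benzyloxy)-2,6-dihydroxyphenyl]-3-phenylpropanoic acid (present as its tetrabutylammonium and potassium salts) | O=C(O)C[C@H](c1ccccc1)c1c(O)cc(OCc2ccccc2)cc1O | intermediate (not isolated)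
18 | methyl (3R)-3-[4-(benzyloxy)-2,6-dimethoxyphenyl]-3-phenylpropanoate | COC(=O)C[C@H](c1ccccc1)c1c(OC)cc(OCc2ccccc2)cc1OC | intermediate
19 | methyl (3R)-3-(4-hydroxy-2,6-dimethoxyphenyl)-3-phenylpropanoate | COC(=O)C[C@H](c1ccccc1)c1c(OC)cc(O)cc1OC | intermediate
20 | difluoroboron chelate of 21 | COC(=O)C[C@H](c1ccccc1)c1c(OC)cc2O[B-](F)(F)[O+]=C(C)c2c1OC | intermediate (not isolated)
21 | methyl (3R)-3-(3-acetyl-4-hydroxy-2,6-dimethoxyphenyl)-3-phenylpropanoate | COC(=O)C[C@H](c1ccccc1)c1c(OC)cc(O)c(C(C)=O)c1OC | intermediate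
22 | 4-methoxybenzaldehyde | COc1ccc(C=O)cc1 | starting material
23 | (3R)-3-{4-hydroxy-2,6-dimethoxy-3-[(2E)-3-(4-methoxyphenyl)prop-2-enoyl]phenyl}-3-phenylpropanoic acid | O=C(O)C[C@H](c1ccccc1)c1c(OC)cc(O)c(C(=O)/C=C/c2ccc(OC)cc2)c1OC | intermediate
24 | (3R)-3-[5,7-dimethoxy-2-(4-methoxyphenyl)-4-oxo-4H-chromen-6-yl]-3-phenylpropanoic acid | O=C(O)C[C@H](c1ccccc1)c1c(OC)cc2oc(-c3ccc(OC)cc3)cc(=O)c2c1OC | intermediate
25 | (3R)-3-[5,7-dihydroxy-2-(4-hydroxyphenyl)-4-oxo-4H-chromen-6-yl]-3-phenylpropanoic acid | O=C(O)C[C@H](c1ccccc1)c1c(O)cc2oc(-c3ccc(O)cc3)cc(=O)c2c1O | target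

**Step count and risks**

Total steps: 11. Longest linear sequence: 10 steps (steps 2 to 11, from 4); step 1 is the convergent branch.

Most likely to fail, in order:

1. Step 5. The donor-stabilised cyclobutenone 3 may open only at temperatures at which the siloxyalkyne 11 suffers oxygen-to-carbon silyl migration to a silylketene. Alternatively, the vinylketene 12 may oligomerise or acylate the product phenol faster than it is trapped, so that conversion of 11 stalls. The fallback sets out from 2 and 11 and comes back at 16. It makes the same vinylketene 12 at 0–25 °C by 1,4-dehydrochlorination instead of ring opening. Ethyl but-2-ynoate and 2 (excess) with catalytic NaH should give, by alkoxide conjugate addition and transesterification, benzyl (2E)-3-(benzyloxy)but-2-enoate F1. LiOH in THF/H2O gives (2E)-3-(benzyloxy)but-2-enoic acid F2, and (COCl)2 with catalytic DMF gives (2E)-3-(benzyloxy)but-2-enoyl chloride F3. Slow addition of F3 to 11 and Et3N in toluene releases 12, which 11 traps near room temperature to give 13. Warming to 80 °C, when 11 is no longer needed, completes the sequence through 14 and 15 to 16.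

2. Step 4. The poorly soluble dilithio species may be deprotonated or oxidised incompletely, or the carboxylate may be silylated incompletely, so that free carboxylic acid adds to the ynol ether during work-up. Propargylic deprotonation with erosion of enantiomeric purity is a second failure process. The fallback sets out from 8 and comes back at 18. It carries the carboxyl carbon at the alcohol oxidation level.
   - LiAlH4 (THF, 0 °C) reduces 8 to (3S)-3-phenylpent-4-yn-1-ol F4.
   - TIPSCl and imidazole in DMF give triisopropyl{[(3S)-3-phenylpent-4-yn-1-yl]oxy}silane F5, whose only acidic proton is the alkyne C–H.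
   - The one-anion sequence (LiN(SiMe3)2; t-BuOOLi; TIPSOTf) gives (3R)-3-phenyl-1,5-bis[(triisopropylsilyl)oxy]pent-1-yne F6.
   - Benzannulation with 3 under the conditions of step 5 gives 5-(benzyloxy)-2-{(1R)-1-phenyl-3-[(triisopropylsilyl)oxy]propyl}-3-[(triisopropylsilyl)oxy]phenol F7.
   - Bu4NF, then K2CO3 and MeI, give (3R)-3-[4-(benzyloxy)-2,6-dimethoxyphenyl]-3-phenylpropan-1-ol F8.
   - TEMPO and PhI(OAc)2 in MeCN/H2O oxidise the primary alcohol to (3R)-3-[4-(benzyloxy)-2,6-dimethoxyphenyl]-3-phenylpropanoic acid F9.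
   - K2CO3 and MeI in DMF give 18.

3. Step 1. The alcohol may cleave the strained vinylogous ester under acid (opening to acetoacetate-type esters), or adventitious water may hydrolyse it faster than the alkoxy groups exchange. The fallback sets out from 1 and comes back at 3. Cold dilute HCl hydrolyses 1 to cyclobutane-1,3-dione F10, which is present largely as its enol. The acidic enol is then O-benzylated with 2 under neutral Mitsunobu conditions (PPh3, DIAD, THF, 0 °C) to give 3.

**Further compounds**

F1 | step 5 | benzyl (2E)-3-(benzyloxy)but-2-enoate | O=C(OCc1ccccc1)/C=C(\C)OCc1ccccc1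
F2 | step 5 | (2E)-3-(benzyloxy)but-2-enoic acid | OC(=O)/C=C(\C)OCc1ccccc1
F3 | step 5 | (2E)-3-(benzyloxy)but-2-enoyl chloride | ClC(=O)/C=C(\C)OCc1ccccc1
F4 | step 4 | (3S)-3-phenylpent-4-yn-1-ol | OCC[C@H](c1ccccc1)C#C
F5 | step 4 | triisopropyl{[(3S)-3-phenylpent-4-yn-1-yl]oxy}silane | CC(C)[Si](C(C)C)(C(C)C)OCC[C@H](c1ccccc1)C#C
F6 | step 4 | (3R)-3-phenyl-1,5-bis[(triisopropylsilyl)oxy]pent-1-yne | CC(C)[Si](C(C)C)(C(C)C)OCC[C@H](c1ccccc1)C#CO[Si](C(C)C)(C(C)C)C(C)C
F7 | step 4 | 5-(benzyloxy)-2-{(1R)-1-phenyl-3-[(triisopropylsilyl)oxy]propyl}-3-[(triisopropylsilyl)oxy]phenol | CC(C)[Si](C(C)C)(C(C)C)OCC[C@H](c1ccccc1)c1c(O)cc(OCc2ccccc2)cc1O[Si](C(C)C)(C(C)C)C(C)C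
F8 | step 4 | (3R)-3-[4-(benzyloxy)-2,6-dimethoxyphenyl]-3-phenylpropan-1-ol | OCC[C@H](c1ccccc1)c1c(OC)cc(OCc2ccccc2)cc1OC
F9 | step 4 | (3R)-3-[4-(benzyloxy)-2,6-dimethoxyphenyl]-3-phenylpropanoic acid | OC(=O)C[C@H](c1ccccc1)c1c(OC)cc(OCc2ccccc2)cc1OC
F10 | step 1 | cyclobutane-1,3-dione | O=C1CC(=O)C1
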